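**Retrosynthetic overview**

1. Vismiaphenone E is a 2,2-dimethyl-2H-chromene (ring C) fused to an acylphloroglucinol ring A. Ring A carries the 4-hydroxybenzoyl group (ring B) at C6, free hydroxyls at C5 and C7 and a prenyl group at C8; there is no stereocentre.
2. The strategy rests on ring A: its oxygens at C5, C7 and C8a lie 1,3,5 around the acyl-bearing C6, which is the folding pattern of a 7-aryl-3,5,7-trioxoheptanoate. Ring A is therefore made from a 2-pyrone by ring opening and Claisen closure, with the ring B oxygen already masked as a MOM ether and the three ring A hydroxyls free.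
3. Late disconnections: the ring B O–MOM bond (last), the C8–prenyl bond (phenoxide C-alkylation), and ring C at O1–C2 and C4–C4a (propargyl aryl ether Claisen rearrangement and oxa-6π closure). The two hydroxyls ortho to the carbonyl are held as acetates during ring C formation so that only the para oxygen can close.
4. The pyrone precursor comes from C-acylation of the dianion of 4-hydroxy-6-methyl-2-pyrone with methyl 4-(methoxymethoxy)benzoate.
5. Ring order: ring B is bought, ring A is formed in step 3, ring C in step 6.

Key step: step 3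

Remark: chromene numbering (O1, C2, C3, C4, C4a, C5–C8, C8a) is used for rings A and C of the late compounds; in the benzophenone intermediates the carbonyl-bearing ring A carbon is C1. The target is achiral, so no step has to set configuration.

**Route**

Step 1
Reactants: 1 methyl 4-hydroxybenzoate
Product: 2 methyl 4-(methoxymethoxy)benzoate
Conditions: MOMCl, K2CO3, acetone, 0 °C to rt
Reagents that add atoms: chloromethyl methyl ether, COCCl
Why: Williamson-type O-alkylation of the phenoxide with the reactive α-chloro ether gives the MOM acetal, which is stable to the strong base of step 2 and the methoxide of step 3.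

Step 2
Reactants: 3 4-hydroxy-6-methyl-2H-pyran-2-one; 2 methyl 4-(methoxymethoxy)benzoate
Product: 5 4-hydroxy-6-{2-[4-(methoxymethoxy)phenyl]-2-oxoethyl}-2H-pyran-2-one, via dilithio pyrone dianion 4 (not isolated)
Conditions: 3 (2.1 equiv), LiN(iPr)2 (4.3 equiv), THF, −78 to 0 °C; then 2 (1.0 equiv), 0 °C to rt; cold 1 M HCl
Reagents that add atoms: none
Why: The 6-methyl group of the 4-oxido-2-pyrone is vinylogously acidic, so a second equivalent of LiN(iPr)2 gives the C,O-dianion, whose exocyclic carbon undergoes Claisen-type C-acylation by the non-enolizable aryl ester; the second equivalent of dianion deprotonates the doubly activated methylene of the product and so stops further addition.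

Step 3
Reactants: 5 4-hydroxy-6-{2-[4-(methoxymethoxy)phenyl]-2-oxoethyl}-2H-pyran-2-one
Product: 7 [4-(methoxymethoxy)phenyl](2,4,6-trihydroxyphenyl)methanone, via magnesium-chelated triketo ester 6 (not isolated)
Conditions: Mg(OMe)2 (6 equiv), MeOH, reflux; then cold 1 M HCl
Reagents that add atoms: none
Why: Methoxide from Mg(OMe)2 adds to the lactone carbonyl and opens the 2-pyrone to methyl 7-aryl-3,5,7-trioxoheptanoate, held as its magnesium enolate chelate 6; chain carbon C6, between the C5 and C7 carbonyls, then attacks the ester carbonyl C1, methoxide leaves and the cyclohexane-1,3,5-trione enolizes to the aromatic triol. The closest known reaction type is the Mg(OMe)2-promoted Claisen (Dieckmann-type) cyclization of 6-(2-oxoalkyl)-4-hydroxy-2-pyrones and 3,5,7-triketo esters to acylphloroglucinols. Ring A closes in a 6-exo-trig mode, forming the bond between the acyl-bearing carbon and a hydroxyl-bearing carbon. No stereocentre is formed. The step needs Claisen-mode closure (C6 onto C1) and not aldol-mode closure (C2 onto the C7 ketone, which would lead to a 6-aryl-β-resorcylate). Chelation by the magnesium ion ties C6 into a nucleophilic diketonate and activates the ester, while the aryl ketone, deactivated by its para alkoxy donor, is a poor electrophile; the MOM acetal is inert to methoxide.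

Step 4
Reactants: 7 [4-(methoxymethoxy)phenyl](2,4,6-trihydroxyphenyl)methanone; 8 3-chloro-3-methylbut-1-yne
Product: 9 {2,6-dihydroxy-4-[(2-methylbut-3-yn-2-yl)oxy]phenyl}[4-(methoxymethoxy)phenyl]methanone
Conditions: 8 (1.3 equiv), DBU (1.3 equiv), CuCl2·2H2O (1 mol %), MeCN, 0 °C
Reagents that add atoms: 3-chloro-3-methylbut-1-yne 8, CC(C)(Cl)C#C
Why: Copper-catalysed propargylic etherification of a tertiary propargylic chloride (copper acetylide/allenylidene pathway); the para hydroxyl is the most acidic and the only unhindered one, the two ortho hydroxyls being flanked by the aroyl group and hydrogen-bonded to its carbonyl, as in the known selective 4-O-monoalkylation of 2,4,6-trihydroxyaryl ketones.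

Step 5
Reactants: 9 {2,6-dihydroxy-4-[(2-methylbut-3-yn-2-yl)oxy]phenyl}[4-(methoxymethoxy)phenyl]methanone
Product: 10 2-[4-(methoxymethoxy)benzoyl]-5-[(2-methylbut-3-yn-2-yl)oxy]-1,3-phenylene diacetate
Conditions: Ac2O, pyridine, DMAP (cat.), CH2Cl2, rt
Reagents that add atoms: acetic anhydride, CC(=O)OC(C)=O
Why: DMAP-catalysed acylation caps both ortho hydroxyls, so that after the rearrangement of step 6 the oxygen para to the carbonyl is the only free phenol beside the allene and ring C cannot close onto an ortho oxygen.

Step 6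
Reactants: 10 2-[4-(methoxymethoxy)benzoyl]-5-[(2-methylbut-3-yn-2-yl)oxy]-1,3-phenylene diacetate
Product: 14 6-[4-(methoxymethoxy)benzoyl]-2,2-dimethyl-2H-chromene-5,7-diyl diacetate, via allenyl cyclohexadienone 11 (not isolated), via ortho-allenylphenol 12 (not isolated), via ortho-quinone methide 13 (not isolated)
Conditions: o-xylene, 140 °C
Reagents that add atoms: none
Why: Aromatic propargyl Claisen rearrangement ([3,3]) to either of the two equivalent ortho carbons, enolization, [1,5]-hydrogen shift from the new phenol to the allene and oxa-6π electrocyclization of the ortho-quinone methide form the 2,2-dimethyl-2H-chromene; the symmetry of 10 and the acetate caps leave a single regiochemical outcome, with O1 para to the carbonyl.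

Step 7
Reactants: 14 6-[4-(methoxymethoxy)benzoyl]-2,2-dimethyl-2H-chromene-5,7-diyl diacetate
Product: 15 (5,7-dihydroxy-2,2-dimethyl-2H-chromen-6-yl)[4-(methoxymethoxy)phenyl]methanone
Conditions: K2CO3, MeOH, 0 °C to rt; then cold 1 M HCl
Reagents that add atoms: none
Why: Base-mediated transesterification (methanolysis) of the two aryl acetates; the MOM acetal, the chromene and the diaryl ketone are inert to carbonate in methanol at or below room temperature.

Step 8
Reactants: 15 (5,7-dihydroxy-2,2-dimethyl-2H-chromen-6-yl)[4-(methoxymethoxy)phenyl]methanone; 16 prenyl bromide (1-bromo-3-methylbut-2-ene)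
Product: 17 [5,7-dihydroxy-2,2-dimethyl-8-(3-methylbut-2-en-1-yl)-2H-chromen-6-yl][4-(methoxymethoxy)phenyl]methanone
Conditions: 16 (1.2 equiv), 10% aq KOH, 0 °C to rt
Reagents that add atoms: prenyl bromide 16, CC(C)=CCBr
Why: C-alkylation of an ambident acylphloroglucinol-type phenoxide with an allylic bromide: C8 is the only unsubstituted ring A carbon, ortho to the C7 phenoxide and para to the C5 phenoxide, and in water the strongly solvated oxygens are poor nucleophiles, so SN2 attack through carbon is favoured.

Step 9
Reactants: 17 [5,7-dihydroxy-2,2-dimethyl-8-(3-methylbut-2-en-1-yl)-2H-chromen-6-yl][4-(methoxymethoxy)phenyl]methanone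
Product: 18 vismiaphenone E, [5,7-dihydroxy-2,2-dimethyl-8-(3-methylbut-2-en-1-yl)-2H-chromen-6-yl](4-hydroxyphenyl)methanone
Conditions: HCl (1 M in MeOH), rt to 40 °C
Reagents that add atoms: none
Why: Acid-catalysed transacetalization of the aryl MOM ether to dimethoxymethane under mild conditions (dilute methanolic HCl, no heating above 40 °C) that the chromene and the ortho-prenylphenol are expected to tolerate.

**Compound list**

1 | methyl 4-hydroxybenzoate | COC(=O)c1ccc(O)cc1 | starting material
2 | methyl 4-(methoxymethoxy)benzoate | COCOc1ccc(cc1)C(=O)OC | intermediate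
3 | 4-hydroxy-6-methyl-2H-pyran-2-one | CC1=CC(O)=CC(=O)O1 | starting material
4 | dilithium salt of the C,O-dianion of 3 (4-oxido, 6-lithiomethyl; not isolated) | [Li+].[Li+].[CH2-]C1=CC([O-])=CC(=O)O1 | intermediate
5 | 4-hydroxy-6-{2-[4-(methoxymethoxy)phenyl]-2-oxoethyl}-2H-pyran-2-one | O=C1C=C(O)C=C(CC(=O)c2ccc(OCOC)cc2)O1 | intermediate
6 | methyl 7-[4-(methoxymethoxy)phenyl]-3,5,7-trioxoheptanoate, present as its magnesium enolate chelate (not isolated; SMILES of the neutral triketo ester) | COC(=O)CC(=O)CC(=O)CC(=O)c1ccc(OCOC)cc1 | intermediate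
7 | [4-(methoxymethoxy)phenyl](2,4,6-trihydroxyphenyl)methanone | COCOc1ccc(cc1)C(=O)c1c(O)cc(O)cc1O | intermediate
8 | 3-chloro-3-methylbut-1-yne | CC(C)(Cl)C#C | starting material
9 | {2,6-dihydroxy-4-[(2-methylbut-3-yn-2-yl)oxy]phenyl}[4-(methoxymethoxy)phenyl]methanone | COCOc1ccc(cc1)C(=O)c1c(O)cc(OC(C)(C)C#C)cc1O | intermediate
10 | 2-[4-(methoxymethoxy)benzoyl]-5-[(2-methylbut-3-yn-2-yl)oxy]-1,3-phenylene diacetate | COCOc1ccc(cc1)C(=O)c1c(OC(C)=O)cc(OC(C)(C)C#C)cc1OC(C)=O | intermediate
11 | 3,5-diacetoxy-4-[4-(methoxymethoxy)benzoyl]-6-(3-methylbuta-1,2-dien-1-yl)cyclohexa-2,4-dien-1-one (racemic, not isolated) | O=C1C=C(OC(C)=O)C(C(=O)c2ccc(OCOC)cc2)=C(OC(C)=O)C1C=C=C(C)C | intermediate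
12 | 5-hydroxy-2-[4-(methoxymethoxy)benzoyl]-4-(3-methylbuta-1,2-dien-1-yl)-1,3-phenylene diacetate (not isolated) | COCOc1ccc(cc1)C(=O)c1c(OC(C)=O)cc(O)c(C=C=C(C)C)c1OC(C)=O | intermediate
13 | 3,5-diacetoxy-4-[4-(methoxymethoxy)benzoyl]-6-(3-methylbut-2-en-1-ylidene)cyclohexa-2,4-dien-1-one (ortho-quinone methide, not isolated) | O=C1C=C(OC(C)=O)C(C(=O)c2ccc(OCOC)cc2)=C(OC(C)=O)C1=CC=C(C)C | intermediate
14 | 6-[4-(methoxymethoxy)benzoyl]-2,2-dimethyl-2H-chromene-5,7-diyl diacetate | COCOc1ccc(cc1)C(=O)c1c(OC(C)=O)cc2OC(C)(C)C=Cc2c1OC(C)=O | intermediate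
15 | (5,7-dihydroxy-2,2-dimethyl-2H-chromen-6-yl)[4-(methoxymethoxy)phenyl]methanone | COCOc1ccc(cc1)C(=O)c1c(O)cc2OC(C)(C)C=Cc2c1O | intermediate
16 | prenyl bromide (1-bromo-3-methylbut-2-ene) | CC(C)=CCBr | starting material
17 | [5,7-dihydroxy-2,2-dimethyl-8-(3-methylbut-2-en-1-yl)-2H-chromen-6-yl][4-(methoxymethoxy)phenyl]methanone | COCOc1ccc(cc1)C(=O)c1c(O)c(CC=C(C)C)c2OC(C)(C)C=Cc2c1O | intermediate
18 | vismiaphenone E, [5,7-dihydroxy-2,2-dimethyl-8-(3-methylbut-2-en-1-yl)-2H-chromen-6-yl](4-hydroxyphenyl)methanone | CC(C)=CCc1c(O)c(C(=O)c2ccc(O)cc2)c(O)c2c1OC(C)(C)C=C2 | target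

**Step count**

Total step count: 9
Longest linear sequence: 9 steps (steps 1 to 9, from methyl 4-hydroxybenzoate 1; the pyrone 3 enters at step 2)

**Steps most likely to fail**

Step 3 (key step). The open-chain triketo ester may close in the aldol mode (C2 onto the aryl ketone, followed by dehydration to a resorcylate), or it may relactonize to the pyrone without cyclizing. Fallback: ring A is brought in preformed as an aryllithium instead of being built from the pyrone. The fallback sets out from ester 2. 1,3,5-Tris(benzyloxy)benzene would be lithiated between two benzyloxy groups (n-BuLi, TMEDA, THF, 0 °C) and the aryllithium added once to 2 at −78 °C; a second addition to the doubly ortho-substituted ketone is sterically blocked. This should give [4-(methoxymethoxy)phenyl][2,4,6-tris(benzyloxy)phenyl]methanone F1. Hydrogenolysis of the three benzyl ethers (H2, Pd/C, EtOAc, rt), at a stage that holds no alkene, would return the route at triol 7 with the MOM ether intact.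

Step 8. O-alkylation of the C5 and C7 phenoxides, and a second alkylation with dearomatization, may compete with attack through C8. Fallback: the prenyl group is delivered from oxygen by a sigmatropic shift. The fallback sets out from 15. Copper-catalysed etherification with 3-chloro-3-methylbut-1-yne 8 (DBU, CuCl2·2H2O, MeCN, 0 °C) should take place at the C7 hydroxyl, which has a free neighbour at C8, whereas the C5 hydroxyl is wedged between the aroyl group and the peri C4–H. It should give {5-hydroxy-2,2-dimethyl-7-[(2-methylbut-3-yn-2-yl)oxy]-2H-chromen-6-yl}[4-(methoxymethoxy)phenyl]methanone F2. Semihydrogenation of the terminal alkyne (H2, Pd/CaCO3 poisoned with Pb(OAc)2, quinoline, EtOAc) would give {5-hydroxy-2,2-dimethyl-7-[(2-methylbut-3-en-2-yl)oxy]-2H-chromen-6-yl}[4-(methoxymethoxy)phenyl]methanone F3. Heating F3 (toluene, 110 °C) should bring about the aromatic Claisen rearrangement ([3,3]) to C8, the only open ortho position, which turns the 1,1-dimethylallyl ether into the C8 prenyl group and frees the C7 hydroxyl. The fallback comes back to the route at 17.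

Step 9. Under the acid needed to cleave the MOM ether, the C7 hydroxyl may add across the protonated prenyl double bond to close a chroman ring, and the chromene may be hydrated or isomerized. Fallback: the protecting group on ring B is exchanged before the prenyl group is present, so that the last deprotection uses fluoride. The fallback sets out from 15. Methanolic HCl at rt would remove the MOM group, at a stage with no prenyl group, and give (5,7-dihydroxy-2,2-dimethyl-2H-chromen-6-yl)(4-hydroxyphenyl)methanone F4. Silylation with iPr3SiCl and imidazole (DMF, 0 °C) should select the unhindered ring B phenol over the two hindered, carbonyl-flanked ring A hydroxyls and give (5,7-dihydroxy-2,2-dimethyl-2H-chromen-6-yl){4-[tri(propan-2-yl)silyloxy]phenyl}methanone F5. C8 prenylation under non-aqueous conditions (prenyl bromide 16, NaH, toluene, 0 °C to rt) would give [5,7-dihydroxy-2,2-dimethyl-8-(3-methylbut-2-en-1-yl)-2H-chromen-6-yl]{4-[tri(propan-2-yl)silyloxy]phenyl}methanone F6. Desilylation with Bu4NF buffered with AcOH (THF, 0 °C) comes back to the route at the target 18.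

**Further compounds**

F1 | step 3 | [4-(methoxymethoxy)phenyl][2,4,6-tris(benzyloxy)phenyl]methanone | COCOc1ccc(cc1)C(=O)c1c(OCc2ccccc2)cc(OCc2ccccc2)cc1OCc1ccccc1
F2 | step 8 | {5-hydroxy-2,2-dimethyl-7-[(2-methylbut-3-yn-2-yl)oxy]-2H-chromen-6-yl}[4-(methoxymethoxy)phenyl]methanone | COCOc1ccc(cc1)C(=O)c1c(OC(C)(C)C#C)cc2OC(C)(C)C=Cc2c1O
F3 | step 8 | {5-hydroxy-2,2-dimethyl-7-[(2-methylbut-3-en-2-yl)oxy]-2H-chromen-6-yl}[4-(methoxymethoxy)phenyl]methanone | COCOc1ccc(cc1)C(=O)c1c(OC(C)(C)C=C)cc2OC(C)(C)C=Cc2c1O
F4 | step 9 | (5,7-dihydroxy-2,2-dimethyl-2H-chromen-6-yl)(4-hydroxyphenyl)methanone | Oc1ccc(cc1)C(=O)c1c(O)cc2OC(C)(C)C=Cc2c1O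
F5 | step 9 | (5,7-dihydroxy-2,2-dimethyl-2H-chromen-6-yl){4-[tri(propan-2-yl)silyloxy]phenyl}methanone | CC(C)[Si](Oc1ccc(cc1)C(=O)c1c(O)cc2OC(C)(C)C=Cc2c1O)(C(C)C)C(C)C
F6 | step 9 | [5,7-dihydroxy-2,2-dimethyl-8-(3-methylbut-2-en-1-yl)-2H-chromen-6-yl]{4-[tri(propan-2-yl)silyloxy]phenyl}methanone | CC(C)[Si](Oc1ccc(cc1)C(=O)c1c(O)c(CC=C(C)C)c2OC(C)(C)C=Cc2c1O)(C(C)C)C(C)C
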